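**Target:** (E)-3-[(2R,3S)-2-(3,4-dimethoxyphenyl)-7-hydroxy-3-(hydroxymethyl)-2,3-dihydro-1-benzofuran-5-yl]prop-2-enoic acid, compound 22. Abbreviations: TBS = tert-butyldimethylsilyl; Bpin = 4,4,5,5-tetramethyl-1,3,2-dioxaborolan-2-yl.

## Analysis of the target

Compound 22 is a 2-aryl-2,3-dihydro-1-benzofuran: a dihydrofuran ring (O1, C2, C3, C3a, C7a) fused to a benzo ring (C3a, C4, C5, C6, C7, C7a). C2 carries a 3,4-dimethoxyphenyl group and C3 a hydroxymethyl group. These two adjacent stereocentres are trans, with absolute configuration (2R,3S). The benzo ring has four substituents: O1 on C7a, a free phenol on C7, an (E)-propenoic acid on C5 and C3 on C3a, with hydrogen only at C4 and C6. The sensitive sites are the C2–O1 bond (a benzylic ether activated by the dimethoxyphenyl ring, prone to ionisation by acid or hydride abstraction by oxidants), the catechol-like O1/C7–OH pair, and the cinnamic acid. The difficulty is twofold: the trans C2/C3 pair must be set in the absolute sense, and the benzo ring needs a 1,2,3,5-pattern that is hard to reach by aromatic substitution, because the dimethoxyphenyl ring is the more reactive arene. The strategy rests on one feature: O1 on C7a and the side-chain carbon on C5 are para. That is the orientation a 2-oxygenated diene and a propiolate give in a [4+2] cycloaddition, so the benzo ring can be built onto an enantiopure dihydrofuran, with boron marking C7 for the phenol.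

## Retrosynthetic reasoning

**22 to 21.** The last forward operation is cleavage of the O–Si bond of the primary silyl ether in 21. The silyl group is needed for the one strongly basic step (lactone enolisation) and is harmless in all later steps. Its removal must leave the C2–O1 bond and the acid untouched.

**21 to 18 and 19.** The Cα=Cβ bond of the propenoic acid is cut, giving aldehyde 18 and malonic acid 19. This delivers the free (E)-acid in one step, with no ester to hydrolyse, and the condensation tolerates a free phenol.

**18 to 17 to 16.** The aldehyde carbon is traced through benzylic alcohol 17 to the methyl ester of 16. Full reduction followed by benzylic oxidation is chosen over a partial reduction because both operations are dependable on an aryl ester.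

**16 to 15.** The C7–O bond is replaced by a C7–B bond. A boronate is a masked phenol that survives cycloaddition and dehydrogenation. An oxygen at this position of the diene would act as a second donor and compete with O1 for control of the regiochemistry.

**15 to 12 and 13 (via 14).** After formally returning two hydrogens (C3a and C6, giving 14), the bonds C3a–C4 and C5–C6 are cut. This removes the whole benzo ring and leaves diene 12 and methyl propiolate 13. The cut is made here because the para relation of O1 and C5 matches the polarity of an enol-ether diene and a propiolate, and because C2 and C3 lie outside the reacting π-system. The forward step must give the C5 ester regioisomer and must dehydrogenate the ring without oxidising C2–H.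

**12 to 10 and 11.** The bond between the dihydrofuran carbon that becomes C7a and the vinyl carbon that becomes C7 is cut. Enol triflate 10 and geminal diboronate 11 result. One coupling installs C6, C7 and the boron together.

**10 to 9 to 8 to 7.** The ketene acetal triflate comes from the enolate of lactone 9. The lactone already holds O1, C2, C3 and the carbons that become C3a and C7a. Silyl ether 9 comes from alcohol 8, and 8 from acid 7 by reduction of the carboxyl group in the presence of the lactone.

**7 to 6 to 3 and 4.** The C2–C3 bond (target numbering) is an aldol bond between the α-carbon of succinate imide 3 and aldehyde 4. The lactone C–O bond forms from the aldol oxygen and the distal ester. A syn aldol becomes a trans lactone on ring closure, so one auxiliary-controlled step sets both centres, and hydrolysis of imide 6 returns the auxiliary.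

**3 to 1 and 2.** The imide N–acyl bond is cut to oxazolidinone 1 and acid chloride 2.

## Alternatives that were turned down

**Alternative 1: ring contraction of a flavanone.**
- Disconnection: the C3–C3a bond of ester A2 is traced back to the carbonyl–aryl bond of enantioenriched flavanone A1.
- Forward key step: a trivalent iodine oxidant in an acidic orthoformate medium activates the carbon next to the carbonyl of A1. The benzo carbon then shifts from the carbonyl carbon to that carbon, and the old carbonyl carbon leaves the ring as a methyl ester, giving trans ester A2.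
- For it: the key step is a known reaction type. It gives the trans 2-aryl-3-carboxylate directly, the bromine at C5 is ready for a Heck reaction, and A1 is a few steps from aldehyde 4. The whole route would be about eight steps, clearly shorter than the thirteen proposed here.
- Against it: the outcome depends on which group migrates. In A1 the C2 aryl group is a dimethoxyphenyl ring with high migratory aptitude, while the benzo ring is deactivated by bromine and an acyloxy group, so a shift of the C2 aryl group from C2 to C3 should compete strongly. The acidic medium can also open the pyranone ring reversibly or ionise C2, which puts the enantiomeric purity at risk, and the oxidant can attack the dimethoxyphenyl ring.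
- Comparison: Alternative 1 is stronger on step count. The chosen route offers instead stereocentres set by an auxiliary with a predictable sense, and a ring-forming step governed by orbital polarity and not by a contest of migrating groups.

**Alternative 2: [4+1] annulation of an ortho-quinone methide with a chiral sulfonium ylide.**
- Disconnection: C2–C3 and O1–C2 of A6 are cut, giving sulfone A3 and benzylic sulfonium salt A5.
- Forward key step: a carbonate base expels the sulfinate group from A3 to unmask ortho-quinone methide A4, and deprotonates A5 at its benzylic carbon. The carbanion adds to the exocyclic carbon of A4 (C2–C3), and the phenoxide displaces the sulfide at C2 (O1–C2) to close the ring as A6.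
- For it: it is the most convergent plan. Both stereocentres and the heterocycle form in one step, the anti arrangement in the ring-closing displacement favours trans, and the arene substituents are bought. It would need roughly eight steps.
- Against it: A4 carries a CH2O group on its exocyclic carbon and can lose the quinone methide by a 1,5-hydrogen shift before the ylide adds. The ylide from A5 is only semi-stabilised and electron-rich, so rearrangement competes. Absolute control would depend on face discrimination between two transient planar partners with no rigid organising element, and the chiral sulfide is stoichiometric.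
- Comparison: Alternative 2 is stronger on convergence and step economy. The chosen route offers stereocontrol from a closed, well-understood transition state, fixed in a lactone before the arene exists.

**Alternative 3: anodic benzylic oxidation with phenol capture.**
- Disconnection: only O1–C2 of A8 is cut, leading to phenol A7, in which the C3 centre is already set.
- Forward key step: constant-current electrolysis at a carbon anode oxidises the dimethoxyarene of A7 to a benzylic cation at C2, and the ortho phenol oxygen closes the ring to give A8.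
- For it: the fully substituted benzo ring, with the C5 ester and the C7 oxygen, comes from a purchasable arene, so no boron-to-oxygen exchange is needed. Only one stereocentre must be made beforehand, and the oxidation uses no reagent.
- Against it: the free ortho-alkoxyphenol of A7 is oxidised at a potential close to that of the dimethoxyarene, so phenoxonium chemistry competes. The C2–H of A8 is a more easily oxidised benzylic ether than the CH2 of A7, and a further oxidation there would aromatise the furan ring and erase both centres. The trans selectivity rests only on the preference of the cation capture. Making A7 in enantiopure form needs about as many steps as are saved.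
- Comparison: Alternative 3 is as strong or stronger on the arene substitution pattern. The chosen route offers a ring-forming step that cannot touch C2 or C3, both of which are fixed beforehand.

Key step: step 8

## Route

Assumption: compounds 1, 2 and 11 are taken as purchasable; benzofuran numbering (O1, C2, C3, C3a, C4 to C7, C7a) is used for the carbons of every intermediate that end up in 22.

Step 1
Reactants: 1 (R)-4-benzyl-1,3-oxazolidin-2-one; 2 methyl 4-chloro-4-oxobutanoate
Product: 3 methyl 4-[(4R)-4-benzyl-2-oxo-1,3-oxazolidin-3-yl]-4-oxobutanoate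
Conditions: n-BuLi, THF, −78 °C; then 2, −78 → 0 °C
Reagents that add atoms: none
Why: N-acylation of the lithiated oxazolidinone; the acid chloride is far more electrophilic than the methyl ester of 2, so only the imide should form.

Step 2
Reactants: 3 methyl 4-[(4R)-4-benzyl-2-oxo-1,3-oxazolidin-3-yl]-4-oxobutanoate; 4 3,4-dimethoxybenzaldehyde
Product: 6 (4R)-4-benzyl-3-[(2R,3R)-2-(3,4-dimethoxyphenyl)-5-oxooxolane-3-carbonyl]-1,3-oxazolidin-2-one, via syn-aldol adduct 5 (not isolated)
Conditions: n-Bu2BOTf, i-Pr2NEt, CH2Cl2, 0 °C; 4, −78 °C → rt; H2O2, pH 7 buffer, MeOH, 0 °C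
Reagents that add atoms: none
Why: Evans syn-aldol reaction: boron binds the imide carbonyl, so the (Z)-enolate forms at the imide α-carbon and reacts through a Zimmerman–Traxler chair in which the (R)-benzyl group blocks one enolate face, which should set both new centres as (R,R)-syn; the aldolate oxygen then attacks the distal methyl ester (5-exo-trig), and the syn pair becomes the trans lactone.

Step 3
Reactants: 6 (4R)-4-benzyl-3-[(2R,3R)-2-(3,4-dimethoxyphenyl)-5-oxooxolane-3-carbonyl]-1,3-oxazolidin-2-one
Product: 7 (2R,3R)-2-(3,4-dimethoxyphenyl)-5-oxooxolane-3-carboxylic acid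
Conditions: LiOH, H2O2, THF/H2O, 0 °C; aq. Na2SO3; then 1 M HCl
Reagents that add atoms: hydrogen peroxide, OO
Why: Hydroperoxide cleaves the exocyclic imide carbonyl selectively and releases 1 for recovery; any lactone opened by hydroxide recloses on acidification, and the trans arrangement is also the thermodynamic one, so the α-centre is not at risk.

Step 4
Reactants: 7 (2R,3R)-2-(3,4-dimethoxyphenyl)-5-oxooxolane-3-carboxylic acid
Product: 8 (4S,5R)-5-(3,4-dimethoxyphenyl)-4-(hydroxymethyl)oxolan-2-one
Conditions: BH3·SMe2, THF, 0 °C → rt; MeOH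
Reagents that add atoms: none
Why: Borane reduces a carboxylic acid through its acyloxyborane much faster than a lactone, so the lactone carbonyl should survive; no stereocentre is touched (the descriptor at the former α-carbon changes only because the priorities change).

Step 5
Reactants: 8 (4S,5R)-5-(3,4-dimethoxyphenyl)-4-(hydroxymethyl)oxolan-2-one
Product: 9 (4S,5R)-4-(TBS-oxymethyl)-5-(3,4-dimethoxyphenyl)oxolan-2-one
Conditions: TBSCl, imidazole, CH2Cl2, 0 °C → rt
Reagents that add atoms: tert-butyldimethylsilyl chloride, CC(C)(C)[Si](C)(C)Cl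
Why: Standard silylation of a primary alcohol; it removes the acidic O–H before the strong base of step 6 and prevents transfer of the lactone acyl group to the primary oxygen.

Step 6
Reactants: 9 (4S,5R)-4-(TBS-oxymethyl)-5-(3,4-dimethoxyphenyl)oxolan-2-one
Product: 10 (2R,3S)-3-(TBS-oxymethyl)-2-(3,4-dimethoxyphenyl)-2,3-dihydrofuran-5-yl trifluoromethanesulfonate
Conditions: KN(SiMe3)2, PhNTf2, THF/DMPU, −78 °C
Reagents that add atoms: N-phenylbis(trifluoromethanesulfonimide), O=S(=O)(N(c1ccccc1)S(=O)(=O)C(F)(F)F)C(F)(F)F
Why: Kinetic enolisation at the only α-CH2 of the lactone and O-sulfonylation of the potassium enolate (ketene acetal triflate formation); the two stereocentres are β and γ to the carbonyl and cannot enolise.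

Step 7
Reactants: 10 (2R,3S)-3-(TBS-oxymethyl)-2-(3,4-dimethoxyphenyl)-2,3-dihydrofuran-5-yl trifluoromethanesulfonate; 11 1,1-bis(Bpin)ethene
Product: 12 (2R,3S)-3-(TBS-oxymethyl)-2-(3,4-dimethoxyphenyl)-5-[1-(Bpin)ethenyl]-2,3-dihydrofuran
Conditions: Pd(PPh3)4 (5 mol %), 11 (2.5 equiv), 3 M aq. Cs2CO3, THF, rt
Reagents that add atoms: none
Why: Suzuki–Miyaura coupling: zerovalent palladium inserts into the C–OTf bond and one boron of the geminal diboronate transmetalates; a geminal diboronate is activated by its neighbouring boron and should react faster than the mono-boronate product, and the excess of 11 further suppresses a second coupling.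

Step 8
Reactants: 12 (2R,3S)-3-(TBS-oxymethyl)-2-(3,4-dimethoxyphenyl)-5-[1-(Bpin)ethenyl]-2,3-dihydrofuran; 13 methyl propiolate
Product: 15 methyl (2R,3S)-3-(TBS-oxymethyl)-2-(3,4-dimethoxyphenyl)-7-(Bpin)-2,3-dihydro-1-benzofuran-5-carboxylate, via 3a,6-dihydro cycloadduct 14 (not isolated)
Conditions: 13 (5 equiv), PhMe, 90 °C (sealed tube); then DDQ (1.05 equiv), 0 °C → rt
Reagents that add atoms: none
Why: Diels–Alder benzannulation followed by dehydrogenation, the known behaviour of 2-alkoxy-1,3-dienes made from lactone enol triflates towards propiolates. The diene is C3a=C7a–C7=C6; its inner substituents (O1 and the planar boronate) do not hinder the s-cis form, and its only terminal substituent, C3, points outward. O1 raises the HOMO and puts its largest coefficient on C3a, the β-carbon of the enol ether, which bonds to the β-carbon of 13 (the future C4) slightly ahead of the C6–C5 bond in a concerted, asynchronous [4+2] step; the six-membered ring is the only ring formed, and it closes in the cycloaddition itself. The selectivity needed is regiochemical (ester on C5, para to O1), and it is secured by the enol-ether donor and by the steric clash a C4 ester would have with the C3 side chain. The boronate is a weak, cross-conjugated acceptor whose own slight preference points the other way, so it is not counted on to help. The centre at C3a of 14 forms as either epimer and is erased on aromatisation, so no new stereocentre persists, and C2 and C3 lie outside the π-system. DDQ removes hydride from the doubly allylic C6 to give a cation stabilised by O1, and loss of the C3a proton gives the arene; one equivalent at 0 °C is used so that this fast step outruns attack on the benzylic C2–H. The boronate should survive both stages and marks C7 for the hydroxyl.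

Step 9
Reactants: 15 methyl (2R,3S)-3-(TBS-oxymethyl)-2-(3,4-dimethoxyphenyl)-7-(Bpin)-2,3-dihydro-1-benzofuran-5-carboxylate
Product: 16 methyl (2R,3S)-3-(TBS-oxymethyl)-2-(3,4-dimethoxyphenyl)-7-hydroxy-2,3-dihydro-1-benzofuran-5-carboxylate
Conditions: NaBO3·4H2O, THF/H2O, rt
Reagents that add atoms: sodium perborate, [Na+].[O-]OB=O
Why: ipso-Oxidation of an aryl boronate: peroxide adds to boron and the aryl group migrates from boron to oxygen at the same carbon; perborate is mild enough to spare the methyl ester and the silyl ether.

Step 10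
Reactants: 16 methyl (2R,3S)-3-(TBS-oxymethyl)-2-(3,4-dimethoxyphenyl)-7-hydroxy-2,3-dihydro-1-benzofuran-5-carboxylate
Product: 17 (2R,3S)-3-(TBS-oxymethyl)-2-(3,4-dimethoxyphenyl)-5-(hydroxymethyl)-2,3-dihydro-1-benzofuran-7-ol
Conditions: i-Bu2AlH (4 equiv), CH2Cl2, −78 → 0 °C; aq. potassium sodium tartrate
Reagents that add atoms: none
Why: Hydride reduction of the aryl ester to the benzylic alcohol; the phenol only consumes one equivalent of hydride, and the silyl and aryl ethers are inert.

Step 11
Reactants: 17 (2R,3S)-3-(TBS-oxymethyl)-2-(3,4-dimethoxyphenyl)-5-(hydroxymethyl)-2,3-dihydro-1-benzofuran-7-ol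
Product: 18 (2R,3S)-3-(TBS-oxymethyl)-2-(3,4-dimethoxyphenyl)-7-hydroxy-2,3-dihydro-1-benzofuran-5-carbaldehyde
Conditions: MnO2 (activated, excess), CH2Cl2, rt
Reagents that add atoms: none
Why: MnO2 oxidises benzylic alcohols selectively and stops at the aldehyde; the phenol is meta to the carbinol, so no quinone methide can form.

Step 12
Reactants: 18 (2R,3S)-3-(TBS-oxymethyl)-2-(3,4-dimethoxyphenyl)-7-hydroxy-2,3-dihydro-1-benzofuran-5-carbaldehyde; 19 malonic acid
Product: 21 (E)-3-[(2R,3S)-3-(TBS-oxymethyl)-2-(3,4-dimethoxyphenyl)-7-hydroxy-2,3-dihydro-1-benzofuran-5-yl]prop-2-enoic acid, via arylidenemalonic acid 20 (not isolated)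
Conditions: 19 (3 equiv), pyridine, piperidine (cat.), 85 °C; cold aq. citric acid work-up
Reagents that add atoms: none
Why: Knoevenagel–Doebner condensation: amine-catalysed condensation with 19 and decarboxylation in pyridine should give the (E)-cinnamic acid directly, with aryl and carboxyl trans; free phenols are tolerated, as in the classical preparation of hydroxycinnamic acids.

Step 13
Reactants: 21 (E)-3-[(2R,3S)-3-(TBS-oxymethyl)-2-(3,4-dimethoxyphenyl)-7-hydroxy-2,3-dihydro-1-benzofuran-5-yl]prop-2-enoic acid
Product: 22 (E)-3-[(2R,3S)-2-(3,4-dimethoxyphenyl)-7-hydroxy-3-(hydroxymethyl)-2,3-dihydro-1-benzofuran-5-yl]prop-2-enoic acid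
Conditions: HF·pyridine, THF, 0 °C → rt
Reagents that add atoms: none
Why: Fluoride cleaves the primary silyl ether through the strong Si–F bond; the pyridine-buffered medium should be too weakly acidic to ionise the C2–O1 bond or to affect the cinnamic acid.

## Compound list

1 | (R)-4-benzyl-1,3-oxazolidin-2-one | O=C1N[C@H](Cc2ccccc2)CO1 | starting material
2 | methyl 4-chloro-4-oxobutanoate | COC(=O)CCC(=O)Cl | starting material
3 | methyl 4-[(4R)-4-benzyl-2-oxo-1,3-oxazolidin-3-yl]-4-oxobutanoate | COC(=O)CCC(=O)N1[C@H](Cc2ccccc2)COC1=O | intermediate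
4 | 3,4-dimethoxybenzaldehyde | COc1ccc(C=O)cc1OC | starting material
5 | methyl (3R,4R)-3-[(4R)-4-benzyl-2-oxo-1,3-oxazolidine-3-carbonyl]-4-(3,4-dimethoxyphenyl)-4-hydroxybutanoate (syn-aldol adduct) | COc1ccc([C@H](O)[C@@H](CC(=O)OC)C(=O)N2[C@H](Cc3ccccc3)COC2=O)cc1OC | intermediate
6 | (4R)-4-benzyl-3-[(2R,3R)-2-(3,4-dimethoxyphenyl)-5-oxooxolane-3-carbonyl]-1,3-oxazolidin-2-one | COc1ccc([C@@H]2OC(=O)C[C@H]2C(=O)N3[C@H](Cc4ccccc4)COC3=O)cc1OC | intermediate
7 | (2R,3R)-2-(3,4-dimethoxyphenyl)-5-oxooxolane-3-carboxylic acid | COc1ccc([C@@H]2OC(=O)C[C@H]2C(=O)O)cc1OC | intermediate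
8 | (4S,5R)-5-(3,4-dimethoxyphenyl)-4-(hydroxymethyl)oxolan-2-one | COc1ccc([C@@H]2OC(=O)C[C@H]2CO)cc1OC | intermediate
9 | (4S,5R)-4-({[tert-butyl(dimethyl)silyl]oxy}methyl)-5-(3,4-dimethoxyphenyl)oxolan-2-one | COc1ccc([C@@H]2OC(=O)C[C@H]2CO[Si](C)(C)C(C)(C)C)cc1OC | intermediate
10 | (2R,3S)-3-({[tert-butyl(dimethyl)silyl]oxy}methyl)-2-(3,4-dimethoxyphenyl)-2,3-dihydrofuran-5-yl trifluoromethanesulfonate | COc1ccc([C@@H]2OC(OS(=O)(=O)C(F)(F)F)=C[C@H]2CO[Si](C)(C)C(C)(C)C)cc1OC | intermediate
11 | 2,2'-(ethene-1,1-diyl)bis(4,4,5,5-tetramethyl-1,3,2-dioxaborolane) | C=C(B1OC(C)(C)C(C)(C)O1)B1OC(C)(C)C(C)(C)O1 | starting material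
12 | tert-butyl({(2R,3S)-2-(3,4-dimethoxyphenyl)-5-[1-(4,4,5,5-tetramethyl-1,3,2-dioxaborolan-2-yl)ethenyl]-2,3-dihydrofuran-3-yl}methoxy)dimethylsilane | COc1ccc([C@@H]2OC(C(=C)B3OC(C)(C)C(C)(C)O3)=C[C@H]2CO[Si](C)(C)C(C)(C)C)cc1OC | intermediate
13 | methyl propiolate | C#CC(=O)OC | starting material
14 | methyl (2R,3S)-3-({[tert-butyl(dimethyl)silyl]oxy}methyl)-2-(3,4-dimethoxyphenyl)-7-(4,4,5,5-tetramethyl-1,3,2-dioxaborolan-2-yl)-2,3,3a,6-tetrahydro-1-benzofuran-5-carboxylate (either configuration at C3a) | COc1ccc([C@@H]2OC3=C(B4OC(C)(C)C(C)(C)O4)CC(C(=O)OC)=CC3[C@H]2CO[Si](C)(C)C(C)(C)C)cc1OC | intermediate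
15 | methyl (2R,3S)-3-({[tert-butyl(dimethyl)silyl]oxy}methyl)-2-(3,4-dimethoxyphenyl)-7-(4,4,5,5-tetramethyl-1,3,2-dioxaborolan-2-yl)-2,3-dihydro-1-benzofuran-5-carboxylate | COc1ccc([C@@H]2Oc3c(B4OC(C)(C)C(C)(C)O4)cc(C(=O)OC)cc3[C@H]2CO[Si](C)(C)C(C)(C)C)cc1OC | intermediate
16 | methyl (2R,3S)-3-({[tert-butyl(dimethyl)silyl]oxy}methyl)-2-(3,4-dimethoxyphenyl)-7-hydroxy-2,3-dihydro-1-benzofuran-5-carboxylate | COc1ccc([C@@H]2Oc3c(O)cc(C(=O)OC)cc3[C@H]2CO[Si](C)(C)C(C)(C)C)cc1OC | intermediate
17 | (2R,3S)-3-({[tert-butyl(dimethyl)silyl]oxy}methyl)-2-(3,4-dimethoxyphenyl)-5-(hydroxymethyl)-2,3-dihydro-1-benzofuran-7-ol | COc1ccc([C@@H]2Oc3c(O)cc(CO)cc3[C@H]2CO[Si](C)(C)C(C)(C)C)cc1OC | intermediate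
18 | (2R,3S)-3-({[tert-butyl(dimethyl)silyl]oxy}methyl)-2-(3,4-dimethoxyphenyl)-7-hydroxy-2,3-dihydro-1-benzofuran-5-carbaldehyde | COc1ccc([C@@H]2Oc3c(O)cc(C=O)cc3[C@H]2CO[Si](C)(C)C(C)(C)C)cc1OC | intermediate
19 | malonic acid | OC(=O)CC(=O)O | starting material
20 | 2-{[(2R,3S)-3-({[tert-butyl(dimethyl)silyl]oxy}methyl)-2-(3,4-dimethoxyphenyl)-7-hydroxy-2,3-dihydro-1-benzofuran-5-yl]methylidene}propanedioic acid | COc1ccc([C@@H]2Oc3c(O)cc(C=C(C(=O)O)C(=O)O)cc3[C@H]2CO[Si](C)(C)C(C)(C)C)cc1OC | intermediate
21 | (E)-3-[(2R,3S)-3-({[tert-butyl(dimethyl)silyl]oxy}methyl)-2-(3,4-dimethoxyphenyl)-7-hydroxy-2,3-dihydro-1-benzofuran-5-yl]prop-2-enoic acid | COc1ccc([C@@H]2Oc3c(O)cc(/C=C/C(=O)O)cc3[C@H]2CO[Si](C)(C)C(C)(C)C)cc1OC | intermediate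
22 | (E)-3-[(2R,3S)-2-(3,4-dimethoxyphenyl)-7-hydroxy-3-(hydroxymethyl)-2,3-dihydro-1-benzofuran-5-yl]prop-2-enoic acid | COc1ccc([C@@H]2Oc3c(O)cc(/C=C/C(=O)O)cc3[C@H]2CO)cc1OC | target

## Step count and least certain steps

Total: 13 steps. Longest linear sequence: 13 steps (1 and 2 to 22); 4, 11, 13 and 19 enter as single building blocks.

**Step 8 (key step).** Three processes could spoil it. The cycloaddition may be slow, because both inner diene carbons are substituted and the boronate lowers the HOMO slightly; prolonged heating then risks protodeboronation or decomposition of the acid-sensitive enol ether. The regioselectivity may erode if the boronate's own preference competes with that of O1. DDQ may abstract hydride from the dimethoxybenzylic C2–H, which would scramble or destroy the C2 centre. The fallback puts the boron on after the arene is formed. It sets out from 10: Stille coupling with tributyl(vinyl)stannane (Pd(PPh3)4, LiCl, THF, 60 °C) should give the boron-free diene (2R,3S)-3-(TBS-oxymethyl)-2-(3,4-dimethoxyphenyl)-5-ethenyl-2,3-dihydrofuran F1. With 13 this gives the 3a,6-dihydro cycloadduct F2, which is dehydrogenated in the same pot to methyl (2R,3S)-3-(TBS-oxymethyl)-2-(3,4-dimethoxyphenyl)-2,3-dihydro-1-benzofuran-5-carboxylate F3; here the regiochemistry depends on the enol ether alone. Iridium-catalysed C–H borylation ([Ir(OMe)(cod)]2, 4,4'-di-tert-butyl-2,2'-bipyridine, B2pin2, THF, 70 °C) should then select C7–H, whose only ortho neighbour is the tied-back ring oxygen; C4–H lies between two substituents, C6–H is next to the ester, and every C–H of the dimethoxyphenyl ring has an ortho substituent. The fallback returns to the route at 15.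

**Step 7.** The likely failures are a second transmetalation of the remaining boronate of 12 (double coupling) and hydrolysis of the ketene acetal triflate by the aqueous base before oxidative addition. The fallback uses a boron group that cannot transmetalate, under non-aqueous conditions. It sets out from 10: stannylation with (Me3Sn)2 (Pd(PPh3)4, LiCl, THF, 60 °C) should give (2R,3S)-3-(TBS-oxymethyl)-2-(3,4-dimethoxyphenyl)-5-(trimethylstannyl)-2,3-dihydrofuran F4. Stille coupling of F4 with 2-(1-bromoethenyl)-6-methyl-1,3,6,2-dioxazaborocane-4,8-dione (PdCl2(PPh3)2, DMF, 45 °C) should give the N-methyliminodiacetate-protected boryl diene F5. Exchange of the boron ligand (pinacol, NaHCO3, MeOH, 45 °C) returns to the route at 12.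

**Step 6.** A five-membered lactone enolate can undergo Claisen self-condensation before it is trapped, and the resulting triflate is prone to hydrolysis during isolation. The fallback changes the electrophile class. It sets out from 9: KN(SiMe3)2 and (PhO)2P(O)Cl in THF/DMPU at −78 °C should give the ketene acetal phosphate (2R,3S)-3-(TBS-oxymethyl)-2-(3,4-dimethoxyphenyl)-2,3-dihydrofuran-5-yl diphenyl phosphate F6. F6 should tolerate chromatography on base-washed silica and couple with 11 (Pd(PPh3)4, aq. Cs2CO3, DMF, 50 °C), returning to the route at 12.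

**Step 11.** MnO2 may oxidise the electron-rich ortho-alkoxyphenol (phenoxyl radical coupling) in competition with the benzylic oxidation. The fallback carries out the redox adjustment before the phenol is unmasked. It sets out from 15: i-Bu2AlH reduction should give [(2R,3S)-3-(TBS-oxymethyl)-2-(3,4-dimethoxyphenyl)-7-(Bpin)-2,3-dihydro-1-benzofuran-5-yl]methanol F7. MnO2 should then give the corresponding 5-carbaldehyde F8, and NaBO3·4H2O oxidation of the boronate returns to the route at 18; the phenol is never exposed to MnO2.

## Further compounds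

F1 | step 8 | tert-butyl{[(2R,3S)-2-(3,4-dimethoxyphenyl)-5-ethenyl-2,3-dihydrofuran-3-yl]methoxy}dimethylsilane | COc1ccc([C@@H]2OC(C=C)=C[C@H]2CO[Si](C)(C)C(C)(C)C)cc1OC
F2 | step 8 | methyl (2R,3S)-3-({[tert-butyl(dimethyl)silyl]oxy}methyl)-2-(3,4-dimethoxyphenyl)-2,3,3a,6-tetrahydro-1-benzofuran-5-carboxylate (either configuration at C3a) | COc1ccc([C@@H]2OC3=CCC(C(=O)OC)=CC3[C@H]2CO[Si](C)(C)C(C)(C)C)cc1OC
F3 | step 8 | methyl (2R,3S)-3-({[tert-butyl(dimethyl)silyl]oxy}methyl)-2-(3,4-dimethoxyphenyl)-2,3-dihydro-1-benzofuran-5-carboxylate | COc1ccc([C@@H]2Oc3ccc(C(=O)OC)cc3[C@H]2CO[Si](C)(C)C(C)(C)C)cc1OC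
F4 | step 7 | tert-butyl{[(2R,3S)-2-(3,4-dimethoxyphenyl)-5-(trimethylstannyl)-2,3-dihydrofuran-3-yl]methoxy}dimethylsilane | COc1ccc([C@@H]2OC([Sn](C)(C)C)=C[C@H]2CO[Si](C)(C)C(C)(C)C)cc1OC
F5 | step 7 | 2-{1-[(2R,3S)-3-({[tert-butyl(dimethyl)silyl]oxy}methyl)-2-(3,4-dimethoxyphenyl)-2,3-dihydrofuran-5-yl]ethenyl}-6-methyl-1,3,6,2-dioxazaborocane-4,8-dione | COc1ccc([C@@H]2OC(C(=C)B3OC(=O)CN(C)CC(=O)O3)=C[C@H]2CO[Si](C)(C)C(C)(C)C)cc1OC
F6 | step 6 | (2R,3S)-3-({[tert-butyl(dimethyl)silyl]oxy}methyl)-2-(3,4-dimethoxyphenyl)-2,3-dihydrofuran-5-yl diphenyl phosphate | COc1ccc([C@@H]2OC(OP(=O)(Oc3ccccc3)Oc3ccccc3)=C[C@H]2CO[Si](C)(C)C(C)(C)C)cc1OC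
F7 | step 11 | [(2R,3S)-3-({[tert-butyl(dimethyl)silyl]oxy}methyl)-2-(3,4-dimethoxyphenyl)-7-(4,4,5,5-tetramethyl-1,3,2-dioxaborolan-2-yl)-2,3-dihydro-1-benzofuran-5-yl]methanol | COc1ccc([C@@H]2Oc3c(B4OC(C)(C)C(C)(C)O4)cc(CO)cc3[C@H]2CO[Si](C)(C)C(C)(C)C)cc1OC
F8 | step 11 | (2R,3S)-3-({[tert-butyl(dimethyl)silyl]oxy}methyl)-2-(3,4-dimethoxyphenyl)-7-(4,4,5,5-tetramethyl-1,3,2-dioxaborolan-2-yl)-2,3-dihydro-1-benzofuran-5-carbaldehyde | COc1ccc([C@@H]2Oc3c(B4OC(C)(C)C(C)(C)O4)cc(C=O)cc3[C@H]2CO[Si](C)(C)C(C)(C)C)cc1OC
A1 | alternative 1 | (2R)-6-bromo-2-(3,4-dimethoxyphenyl)-4-oxo-3,4-dihydro-2H-1-benzopyran-8-yl 2,2-dimethylpropanoate | COc1ccc([C@@H]2Oc3c(OC(=O)C(C)(C)C)cc(Br)cc3C(=O)C2)cc1OC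
A2 | alternative 1 | methyl (2R,3R)-5-bromo-2-(3,4-dimethoxyphenyl)-7-[(2,2-dimethylpropanoyl)oxy]-2,3-dihydro-1-benzofuran-3-carboxylate | COc1ccc([C@@H]2Oc3c(OC(=O)C(C)(C)C)cc(Br)cc3[C@H]2C(=O)OC)cc1OC
A3 | alternative 2 | 4-bromo-2-[2-{[tert-butyl(dimethyl)silyl]oxy}-1-(4-methylbenzenesulfonyl)ethyl]-6-(methoxymethoxy)phenol (racemic at the sulfonyl carbon) | Cc1ccc(S(=O)(=O)C(CO[Si](C)(C)C(C)(C)C)c2cc(Br)cc(OCOC)c2O)cc1
A4 | alternative 2 | 4-bromo-6-(2-{[tert-butyl(dimethyl)silyl]oxy}ethylidene)-2-(methoxymethoxy)cyclohexa-2,4-dien-1-one | O=C1C(OCOC)=CC(Br)=CC1=CCO[Si](C)(C)C(C)(C)C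
A5 | alternative 2 | (2R,5R)-1-[(3,4-dimethoxyphenyl)methyl]-2,5-dimethylthiolan-1-ium trifluoromethanesulfonate | COc1ccc(C[S+]2[C@H](C)CC[C@H]2C)cc1OC.[O-]S(=O)(=O)C(F)(F)F
A6 | alternative 2 | tert-butyl{[(2R,3S)-5-bromo-2-(3,4-dimethoxyphenyl)-7-(methoxymethoxy)-2,3-dihydro-1-benzofuran-3-yl]methoxy}dimethylsilane | COc1ccc([C@@H]2Oc3c(OCOC)cc(Br)cc3[C@H]2CO[Si](C)(C)C(C)(C)C)cc1OC
A7 | alternative 3 | methyl 3-[(2S)-1-(3,4-dimethoxyphenyl)-3-{[tri(propan-2-yl)silyl]oxy}propan-2-yl]-4-hydroxy-5-(methoxymethoxy)benzoate | COc1ccc(C[C@H](CO[Si](C(C)C)(C(C)C)C(C)C)c2cc(C(=O)OC)cc(OCOC)c2O)cc1OC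
A8 | alternative 3 | methyl (2R,3S)-2-(3,4-dimethoxyphenyl)-7-(methoxymethoxy)-3-({[tri(propan-2-yl)silyl]oxy}methyl)-2,3-dihydro-1-benzofuran-5-carboxylate | COc1ccc([C@@H]2Oc3c(OCOC)cc(C(=O)OC)cc3[C@H]2CO[Si](C(C)C)(C(C)C)C(C)C)cc1OC
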